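Early on the two earlier runs read close together: Q reads 9.7% in grey and 9.4% in blue at 0.667 h, and 26.3% in both at 1.33 h. By 3.00 h, L reads 0.2% in grey and 0% in blue, yet Q stands well short of the charge, so a dissolved share remains to be converted.

all flasks: L 0.20 M

| charge | E | Z | remark | time |
|---|---|---|---|---|
| grey | 0.40 M | 0.13 M | run made earlier |  |
| blue | 0.40 M | 0.30 M | run made earlier |  |
| flask | 0.400 M | 0.200 M |  | 6.0 h |

| run | time / h | Q / % | L / % |
|---|---|---|---|
| grey | 0.250 | 1.7 | 82.2 |
| grey | 0.667 | 9.7 | 58.8 |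
| grey | 1.33 | 26.3 | 33.1 |
| grey | 2.00 | 44.1 | 12.4 |
| grey | 3.00 | 65.4 | 0.2 |
| grey | 4.00 | 78.1 | 0.5 |
| blue | 0.667 | 9.4 | 59.2 |
| blue | 1.33 | 26.3 | 33.8 |
| blue | 2.00 | 41.6 | 13.9 |
| blue | 2.50 | 52.7 | 0.6 |
| blue | 3.00 | 61.8 | 0 |
| blue | 4.00 | 72.8 | 0 |

(each reading ± 0.3 percentage points)

- L is a solid; its amount is given per volume of the solution
- at the start none of L is in solution

- amount of Q in percent of the L charged, at 40 min, 2.0 h, 4.0 h and 6.0 h

The useful quantity is the late decay constant κ: the rate of forming Q divided by the share of the charge not yet Q, so that a share ratio over an interval gives it. From 3.00 h to 4.00 h, grey gives 0.457 h⁻¹ and blue, with more Z, a lower 0.340 h⁻¹. Interpolation by Z gives, as an estimate for the new flask, κ = 0.409 h⁻¹ and Q of 75.9% at 4.0 h. Carried unchanged to 6.0 h, that κ gives 89.4%.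

The forecast is lower at the end: 9.6%, 43.1%, 75.9% and 85.5%, on the ground that “The remaining 24% then decays at about 0.3/h”.

The flask gives 9.74%, 43.0%, 75.9% and 87.5%.

    L ⇌ G, rate k1*(cs1 - [G]) while solid is left; crystals form when [G] > cs1 (solubility = 0.130 M, k = 0.0223 min⁻¹)
    G + E → Q (k = 0.0337 M⁻¹ min⁻¹)
    E + Z → J (k = 0.00586 M⁻¹ min⁻¹)

In the flask, κ from 4.0 h to 6.0 h comes to 0.328 h⁻¹, lower than the interpolated 0.409 h⁻¹. At 6.0 h, with L at 0%, G is the unconverted share, and its pseudo-first-order decay follows E, which Z also consumes. Q in the flask stands at 87.5% at 6.0 h through the using up of E together with the hour of reading: with E held, Q reaches 98.0% at 6.0 h, and the flask itself reaches >99.9% at 60.0 h. On that longer stretch E falls from 36.4% to 9.03% of its charge, G from 12.5% to 0.0122%, and κ averages 0.128 h⁻¹.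

(The readings are calculated with made-up constants; scatter was added.)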